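Looking to late times first, I expected this flask to hold [starting material] at a standing level, where dissolution feeds what the catalyst drains.

    starting material + catalyst intermediate A ⇌ catalyst intermediate B (K1 = 6.1 M⁻¹, k1 = 245 M⁻¹ s⁻¹)
    catalyst intermediate B ⇌ free catalyst + product (K2 = 13 M, k2 = 335 s⁻¹)
    solid substrate ⇌ starting material, rate k3*(cs3 - [starting material]) while solid is left; crystals form when [starting material] > cs3 (cs3 = 0.18 M, k3 = 0.0127 s⁻¹)
    partner + free catalyst ⇌ catalyst intermediate A (K4 = 23.6 M⁻¹, k4 = 1190 M⁻¹ s⁻¹)
    gas ⇌ partner, rate k5*(csat - [partner]) (k5 = 0.113 s⁻¹, csat = 85 mM)

solid substrate 0.36 M; gas 85 mM (held); free catalyst 0.055 mol%; time 25 s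

* amount of product at 25 s, in percent of the solid substrate charged
* concentration of partner in solution at 25 s, in percent of saturation

- solid, in amounts per volume of the solution: solid substrate
- at the start none of partner is dissolved
- at the start none of the solid substrate is in solution
- run time (flask): 25 s

I first asked which constants had to be known well. The back step of product release hardly mattered: even with the whole charge as product it ran at 9.28 s⁻¹ against 335 s⁻¹ forward. The binding rate constant mattered little too, since the catalyst forms relax within 0.00660 s. An error in the binding equilibrium arrives damped, reaching the bound share at 0.333 of its size. The dissolution coefficient, solubility and loading pass nearly in full, as product grows with feed times drain. Gas transfer can deliver at most 66.7 % of the charge by 25 s, the solid at most 15.9 %. [Partner] starts at zero and fills with a time constant of 8.85 s, so I took saturation for the binding share as a late-time simplification, one that overstates the share early in the run.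

Binding constant times saturation is 2.01, and the symmetric value of one would make both catalyst forms equal; with [partner] taken at saturation, I reckoned a bound share of 66.7 %. With release taking 0.893 of catalyst intermediate B forward, and 0.198 mM of catalyst, the cycle was a pseudo-first-order drain of 0.0289 s⁻¹. Over the dissolution coefficient that gave 2.28, the drain ratio. The standing level is solubility over one plus this ratio: 0.0549 M, or 15.3 % of the charge, approached with time constant 24.0 s. Integrating, I reckoned 4.17 % product, and 83.4 % of saturation.

The forecast, with “the final release step fast”, gave 3.8 % and 87 %, its yield below mine.

The simulation gave 3.64 % and 86.9 %. Catalyst intermediate A held 59.2 % of the catalyst at 25 s, below my 66.7 %, which puts the drain at 0.0257 s⁻¹ against 0.0127 s⁻¹ for dissolution, a ratio of 2.02. In the neighbour flask read at 1.5 min, catalyst intermediate A held 56.3 %, the ratio becomes 1.92, the level 17.1 % of the charge, and [starting material] stood at 16.5 %.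

Its constants are assumed; the rest is arithmetic.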